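**Retrosynthetic overview**

- Target acid ⇐ its tert-butyl ester ⇐ saturated β-acetoxy γ-lactone; E1cB loss of acetic acid creates the ring C3=C4 double bond last.
- Ring A (the only ring) is built in one flask. C2 of a (3R)-3,16-dihydroxyhexadecanoate trianion adds to the ketone of methyl pyruvate (future C3–C4 bond). The 3-oxygen then lactonises onto the pyruvate carboxyl (O1–C2 bond), and an Ac2O quench supplies the terminal acetate.
- (3R)-Diol ester ⇐ β-keto ester by asymmetric hydrogenation (sets the only stereocentre) ⇐ tert-butyl acetoacetate dianion + 12-bromododecan-1-ol.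

Assumption: the presumed biosynthesis is taken as aldol union of C2 of a 3,16-dioxygenated C16 acyl chain with the keto carbon of a pyruvate-derived three-carbon unit, lactonisation of the 3-oxygen onto that unit's carboxyl, then dehydration to the butenolide.

**Route**

Step 1
Reactants: 1 tert-butyl acetoacetate; 2 12-bromododecan-1-ol
Product: 5 tert-butyl 16-hydroxy-3-oxohexadecanoate, via dilithium dienolate 3 (not isolated), via lithium bromoalkoxide 4 (not isolated)
Conditions: LiN(i-Pr)2 (LDA, 2.6 equiv), 1 (1.3 equiv), THF, 0 °C, 30 min; add 2 (1.0 equiv) pre-treated with LDA (1.0 equiv) in THF at −78 °C; 0 °C → rt, 3 h; cold 1 M HCl quench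
Reagents that add atoms: none
Why: Weiler-type γ-alkylation of an acetoacetate dianion, in which the terminal carbanion of 3 is the most nucleophilic site and displaces the primary bromide of 4 (SN2) while the hydroxyl is masked as its lithium alkoxide, so the whole C16 chain with oxygen at C3 and C16 is assembled without a protecting group and no stereocentre is formed.

Step 2
Reactants: 5 tert-butyl 16-hydroxy-3-oxohexadecanoate
Product: 6 tert-butyl (3R)-3,16-dihydroxyhexadecanoate
Conditions: RuCl2[(R)-BINAP] (0.5 mol %), H2 (10 atm), MeOH, 50 °C; recrystallise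
Reagents that add atoms: none
Why: Noyori asymmetric hydrogenation of a β-keto ester, in which ketone and ester carbonyl chelate ruthenium and hydride is delivered to one carbonyl face, (R)-BINAP giving the (3R)-alcohol (the sense established for simple 3-oxoalkanoates, typically ≥97% ee) while the remote hydroxyl and the tert-butyl ester are untouched.

Step 3
Reactants: 6 tert-butyl (3R)-3,16-dihydroxyhexadecanoate; 7 methyl pyruvate
Product: 11 tert-butyl (2R)-4-acetoxy-2-(13-acetoxytridecyl)-4-methyl-5-oxooxolane-3-carboxylate (mixture of diastereomers at C3 and C4), via trilithium enolate 8 (not isolated), via acyclic aldolate 9 (not isolated), via lactone dialkoxide 10 (not isolated)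
Conditions: LDA (3.3 equiv), THF–DMPU (10:1), −78 → −20 °C, 1 h; 7 (1.5 equiv), −78 °C, 30 min; −78 → −10 °C, 1 h; Ac2O (6 equiv), −10 → 0 °C; aqueous work-up
Reagents that add atoms: acetic anhydride, CC(=O)OC(C)=O
Why: Fráter–Seebach-type aldol cascade that copies the presumed biosynthetic ring construction, in which the chelated β-alkoxide enolate 8 adds through C2 to the ketone of 7, the 3-alkoxide of 9 closes the γ-lactone onto the pyruvate ester (5-exo-trig, loss of methoxide) to give 10, and Ac2O caps both remaining alkoxides, which installs the terminal acetate of the target and turns the tertiary hydroxyl into a leaving group; the carbinol centre of 6 (future C5 of the butenolide) is a spectator throughout and the two new stereocentres, formed as a mixture, are erased in step 4.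

Step 4
Reactants: 11 tert-butyl (2R)-4-acetoxy-2-(13-acetoxytridecyl)-4-methyl-5-oxooxolane-3-carboxylate
Product: 13 (2R)-2-(13-acetoxytridecyl)-4-methyl-5-oxo-2,5-dihydrofuran-3-carboxylic acid (target), via butenolide tert-butyl ester 12 (not isolated)
Conditions: DBU (1.1 equiv), CH2Cl2, 0 °C, 1 h; then TFA (CH2Cl2–TFA 3:1), 0 °C → rt, 2 h
Reagents that add atoms: none
Why: E1cB elimination followed by acidolysis, in which DBU removes the proton α to the tert-butyl ester and the tertiary acetate is expelled to give the tetrasubstituted, doubly conjugated alkene of 12 whatever the relative configuration (ring opening through loss of the lactone oxygen would be a reverse 5-endo-trig process and is disfavoured), the acetic acid released buffers the base, and TFA then quenches it and cleaves the tert-butyl ester through the tert-butyl cation without touching the primary acetate, the lactone or the C5 stereocentre.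

**Compound list**

1 | tert-butyl acetoacetate (tert-butyl 3-oxobutanoate) | CC(=O)CC(=O)OC(C)(C)C | starting material
2 | 12-bromododecan-1-ol | OCCCCCCCCCCCCBr | starting material
3 | dilithium 1-tert-butoxybuta-1,3-diene-1,3-diolate (dianion of 1) | [Li+].[Li+].C=C([O-])C=C([O-])OC(C)(C)C | intermediate
4 | lithium 12-bromododecan-1-olate | [Li+].[O-]CCCCCCCCCCCCBr | intermediate
5 | tert-butyl 16-hydroxy-3-oxohexadecanoate | OCCCCCCCCCCCCCC(=O)CC(=O)OC(C)(C)C | intermediate
6 | tert-butyl (3R)-3,16-dihydroxyhexadecanoate | OCCCCCCCCCCCCC[C@@H](O)CC(=O)OC(C)(C)C | intermediate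
7 | methyl pyruvate (methyl 2-oxopropanoate) | CC(=O)C(=O)OC | starting material
8 | trilithium (3R)-1-tert-butoxyhexadec-1-ene-1,3,16-triolate (trianion of 6: two alkoxides and the ester enolate) | [Li+].[Li+].[Li+].[O-]CCCCCCCCCCCCC[C@@H]([O-])C=C([O-])OC(C)(C)C | intermediate
9 | trilithium salt of 1-tert-butyl 4-methyl 2-[(1R)-1,14-dihydroxytetradecyl]-3-hydroxy-3-methylbutanedioate (C2 and C3 unassigned) | [Li+].[Li+].[Li+].[O-]CCCCCCCCCCCCC[C@@H]([O-])C(C(=O)OC(C)(C)C)C(C)([O-])C(=O)OC | intermediate
10 | dilithium salt of tert-butyl (2R)-4-hydroxy-2-(13-hydroxytridecyl)-4-methyl-5-oxooxolane-3-carboxylate (C3 and C4 unassigned) | [Li+].[Li+].[O-]CCCCCCCCCCCCC[C@H]1OC(=O)C(C)([O-])C1C(=O)OC(C)(C)C | intermediate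
11 | tert-butyl (2R)-4-acetoxy-2-(13-acetoxytridecyl)-4-methyl-5-oxooxolane-3-carboxylate (C3 and C4 unassigned) | CC(=O)OCCCCCCCCCCCCC[C@H]1OC(=O)C(C)(OC(C)=O)C1C(=O)OC(C)(C)C | intermediate
12 | tert-butyl (2R)-2-(13-acetoxytridecyl)-4-methyl-5-oxo-2,5-dihydrofuran-3-carboxylate | CC(=O)OCCCCCCCCCCCCC[C@H]1OC(=O)C(C)=C1C(=O)OC(C)(C)C | intermediate
13 | (2R)-2-(13-acetoxytridecyl)-4-methyl-5-oxo-2,5-dihydrofuran-3-carboxylic acid | CC(=O)OCCCCCCCCCCCCC[C@H]1OC(=O)C(C)=C1C(=O)O | target

**Totals**

Total step count: 4. Longest linear sequence: 4 (from 1 and 2; 7 is purchased).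

**Steps most likely to fail, with fallbacks**

Step 3 (most at risk). Proton transfer from the pyruvate methyl group can quench the enolate, the tertiary aldolate 9 can revert before the ring closes, and incomplete lactonisation before the Ac2O quench gives acyclic acetates. The fallback moves the condensation to the β-keto ester stage and lets a reagent-controlled reduction set the stereocentre as the ring closes; it sets out from 5 and comes back at 12. Acetylation of 5 (Ac2O, pyridine) gives tert-butyl 16-acetoxy-3-oxohexadecanoate F1. Knoevenagel condensation of F1 with 7 (TiCl4, pyridine, THF, 0 °C) gives 1-tert-butyl 4-methyl 2-(14-acetoxytetradecanoyl)-3-methylbut-2-enedioate F2 as an E/Z mixture. CBS reduction of the ketone ((S)-2-methyl-CBS-oxazaborolidine, catecholborane, toluene, −78 °C, the alkenyl group acting as the large substituent) gives 1-tert-butyl 4-methyl (2E)-2-[(1R)-14-acetoxy-1-hydroxytetradecyl]-3-methylbut-2-enedioate F3. F3 has the carbinol cis to the methyl ester and lactonises (PPTS, rt) to 12; the Z isomer is recycled by I2-catalysed isomerisation. Compound 12 then needs only the TFA half of step 4.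

Step 4. DBU may partly racemise C5 of 12 through the 2-oxidofuran before the acid quench; the enantiomeric purity of 13 must be checked by chiral HPLC. The fallback dehydrates without a strong base and converges through the exocyclic alkene; it sets out from 6 and comes back at 12. Step 3 is run with an aqueous NH4Cl quench in place of Ac2O to give tert-butyl (2R)-4-hydroxy-2-(13-hydroxytridecyl)-4-methyl-5-oxooxolane-3-carboxylate F4. Ac2O (1.05 equiv) in pyridine at 0 °C acetylates only the primary hydroxyl, giving tert-butyl (2R)-2-(13-acetoxytridecyl)-4-hydroxy-4-methyl-5-oxooxolane-3-carboxylate F5. SOCl2 in pyridine at 0 °C dehydrates the tertiary alcohol, giving 12 together with its isomer tert-butyl (2R)-2-(13-acetoxytridecyl)-4-methylidene-5-oxooxolane-3-carboxylate F6. RhCl3·3H2O (2 mol %) in EtOH at 60 °C moves the exocyclic double bond of F6 into the ring by hydride addition–elimination, so the mixture converges on 12, which is then cleaved with TFA alone.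

Step 1. The unprotected bromo alkoxide 4 may alkylate sluggishly or oligomerise by O-alkylation. The fallback takes the stereocentre from the chiral pool and bypasses steps 1 and 2; it sets out from 2 and comes back at 6. TBSCl and imidazole convert 2 into (12-bromododecyloxy)(tert-butyl)dimethylsilane F7, and Mg in THF gives [12-(tert-butyldimethylsilyloxy)dodecyl]magnesium bromide F8. Commercial tert-butyl (S)-4-chloro-3-hydroxybutanoate is closed with Ag2O to tert-butyl (S)-2-(oxiran-2-yl)acetate F9. CuI-catalysed opening of F9 by F8 at the terminal epoxide carbon (THF, −40 °C) gives tert-butyl (3R)-16-[(tert-butyldimethylsilyl)oxy]-3-hydroxyhexadecanoate F10 with the carbinol configuration retained. TBAF in THF then gives 6.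

**Further compounds**

F1 | step 3 | tert-butyl 16-acetoxy-3-oxohexadecanoate | CC(=O)OCCCCCCCCCCCCCC(=O)CC(=O)OC(C)(C)C
F2 | step 3 | 1-tert-butyl 4-methyl 2-(14-acetoxytetradecanoyl)-3-methylbut-2-enedioate (E/Z mixture) | CC(=O)OCCCCCCCCCCCCCC(=O)C(C(=O)OC(C)(C)C)=C(C)C(=O)OC
F3 | step 3 | 1-tert-butyl 4-methyl (2E)-2-[(1R)-14-acetoxy-1-hydroxytetradecyl]-3-methylbut-2-enedioate | CC(=O)OCCCCCCCCCCCCC[C@@H](O)/C(C(=O)OC(C)(C)C)=C(/C)C(=O)OC
F4 | step 4 | tert-butyl (2R)-4-hydroxy-2-(13-hydroxytridecyl)-4-methyl-5-oxooxolane-3-carboxylate | OCCCCCCCCCCCCC[C@H]1OC(=O)C(C)(O)C1C(=O)OC(C)(C)C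
F5 | step 4 | tert-butyl (2R)-2-(13-acetoxytridecyl)-4-hydroxy-4-methyl-5-oxooxolane-3-carboxylate | CC(=O)OCCCCCCCCCCCCC[C@H]1OC(=O)C(C)(O)C1C(=O)OC(C)(C)C
F6 | step 4 | tert-butyl (2R)-2-(13-acetoxytridecyl)-4-methylidene-5-oxooxolane-3-carboxylate | CC(=O)OCCCCCCCCCCCCC[C@H]1OC(=O)C(=C)C1C(=O)OC(C)(C)C
F7 | step 1 | (12-bromododecyloxy)(tert-butyl)dimethylsilane | CC(C)(C)[Si](C)(C)OCCCCCCCCCCCCBr
F8 | step 1 | [12-(tert-butyldimethylsilyloxy)dodecyl]magnesium bromide | CC(C)(C)[Si](C)(C)OCCCCCCCCCCCC[Mg]Br
F9 | step 1 | tert-butyl (S)-2-(oxiran-2-yl)acetate | C1O[C@H]1CC(=O)OC(C)(C)C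
F10 | step 1 | tert-butyl (3R)-16-[(tert-butyldimethylsilyl)oxy]-3-hydroxyhexadecanoate | CC(C)(C)[Si](C)(C)OCCCCCCCCCCCCC[C@@H](O)CC(=O)OC(C)(C)C
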